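**Retrosynthetic overview**

1. The target is read as a germacranolide: carbocycle C1–C10 (C1 carbinol, C4 tertiary carbinol, C6 tiglate carbon, C7, C8 lactone carbinol, Z-C9=C10) fused at C7–C8 to the lactone ring O–C8–C7–C11–C12(=O), with exocyclic C13 on C11.
2. Last ring bond cut: C1–C10 of the carbocycle (CrCl2/NiCl2 closure of a Z-vinyl iodide on an aldehyde; C1 is then fixed by oxidation and CBS reduction).
3. Key cut: C7–C11 of the lactone ring. The enabling feature is that C7 sits between two oxygen-bearing carbons, C8 (lactone oxygen) and C6 (acyloxy), with the C6–O bond anti to C7–C11. This is the pattern left by a C6–C7 cis-epoxide opened at C7 by a C11 carbanion tethered through the C8 oxygen (phosphonoacetate, 5-exo); the phosphorus then brings in C13 with formaldehyde in the same flask.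
4. The threo epoxy alcohol comes from hydroxyl-directed epoxidation of a Z,Z-dienol. The dienol comes from asymmetric alkynylation of (Z)-3-iodobut-2-enal (C8–C10) with a C1–C7 alkyne made from geraniol (C4 set by Sharpless epoxidation).
5. Order of ring formation: γ-lactone first (step 12), ten-membered carbocycle second (step 15).

Key step: step 12

Remark (atom labels): the labels C1–C15 used in the Why lines follow the germacrane numbering of the overview (C14 = methyl on C10, C15 = methyl on C4).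
Remark (assumption): the oxirane carbon that becomes C1 is carried from step 10 to step 14 as both epimers, because it is destroyed there.
Remark (assumption): (S,S)-ProPhenol is taken to deliver the alkynylzinc to the Si face of the aldehyde in step 8; if the first Mosher analysis shows the opposite sense, the (R,R)-ligand is used with no other change.

**Route**

Step 1
Reactants: 1 geraniol
Product: 2 (2S,3S)-2,3-epoxygeraniol
Conditions: Ti(OiPr)4 (cat.), L-(+)-diethyl tartrate (cat.), t-BuOOH, 4 Å MS, CH2Cl2, −20 °C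
Reagents that add atoms: tert-butyl hydroperoxide, CC(C)(C)OO
Why: Sharpless asymmetric epoxidation, in which the Ti(OiPr)4–tartrate complex epoxidises only the allylic alkene and L-(+)-tartrate directs oxygen to the face that gives the (2S,3S)-epoxide, which fixes the future C4 configuration.

Step 2
Reactants: 2 (2S,3S)-2,3-epoxygeraniol
Product: 3 (S)-3,7-dimethyloct-6-ene-1,3-diol
Conditions: NaAlH2(OCH2CH2OCH3)2, THF, 0 °C → rt; aq. NaOH
Reagents that add atoms: none
Why: Regioselective reductive opening of a 2,3-epoxy alcohol, in which the alkoxyaluminate formed at O1 delivers hydride to C2 to give the 1,3-diol while the tertiary C–O bond (future C4, S) is untouched.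

Step 3
Reactants: 3 (S)-3,7-dimethyloct-6-ene-1,3-diol
Product: 4 (S)-3,7-dimethyl-1,3-bis(triethylsilyloxy)oct-6-ene
Conditions: Et3SiOTf (2.4 equiv), 2,6-lutidine, CH2Cl2, −78 → 0 °C
Reagents that add atoms: triethylsilyl trifluoromethanesulfonate, CC[Si](CC)(CC)OS(=O)(=O)C(F)(F)F
Why: Silylation with the silyl triflate and a hindered base protects both the primary and the hindered tertiary hydroxyl without touching the stereocentre.

Step 4
Reactants: 4 (S)-3,7-dimethyl-1,3-bis(triethylsilyloxy)oct-6-ene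
Product: 5 (S)-3,7-dimethyl-3-(triethylsilyloxy)oct-6-enal
Conditions: (COCl)2, DMSO, CH2Cl2, −78 → −30 °C; Et3N, → 0 °C
Reagents that add atoms: none
Why: Direct Swern oxidation of a primary triethylsilyl ether, in which the chlorodimethylsulfonium salt attacks only the unhindered primary Si–O oxygen, expels Et3SiCl and the alkoxysulfonium ion collapses to the aldehyde, the tertiary silyl ether being inert.

Step 5
Reactants: 5 (S)-3,7-dimethyl-3-(triethylsilyloxy)oct-6-enal
Product: 6 (S)-4,8-dimethyl-4-(triethylsilyloxy)non-7-en-1-yne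
Conditions: dimethyl (1-diazo-2-oxopropyl)phosphonate, K2CO3, MeOH, 0 °C → rt
Reagents that add atoms: dimethyl (1-diazo-2-oxopropyl)phosphonate, CC(=O)C(=[N+]=[N-])P(=O)(OC)OC
Why: Ohira–Bestmann (Seyferth–Gilbert) homologation under mild carbonate/methanol conditions converts the aldehyde into the terminal alkyne (C6≡C7–H) without β-elimination of the tertiary silyloxy group.

Step 6
Reactants: 7 but-2-yn-1-ol
Product: 8 (Z)-3-iodobut-2-en-1-ol
Conditions: NaAlH2(OCH2CH2OCH3)2, Et2O, 0 °C → rt; then I2, THF, −78 °C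
Reagents that add atoms: iodine, II
Why: Hydroxyl-directed trans-hydroalumination places aluminium on C3 within a five-membered alkoxyaluminate, and iodinolysis of the C–Al bond with retention gives the Z-iodoalkene (iodine cis to the carbinol carbon).

Step 7
Reactants: 8 (Z)-3-iodobut-2-en-1-ol
Product: 9 (Z)-3-iodobut-2-enal
Conditions: MnO2, CH2Cl2, rt, dark
Reagents that add atoms: none
Why: Chemoselective MnO2 oxidation of the allylic alcohol under neutral heterogeneous conditions keeps the Z geometry of the sensitive β-iodo enal, which is used at once.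

Step 8
Reactants: 6 (S)-4,8-dimethyl-4-(triethylsilyloxy)non-7-en-1-yne; 9 (Z)-3-iodobut-2-enal
Product: 10 (2Z,4R,8S)-2-iodo-8,12-dimethyl-8-(triethylsilyloxy)trideca-2,11-dien-5-yn-4-ol
Conditions: Me2Zn, (S,S)-ProPhenol (20 mol %), Ph3P=O (40 mol %), toluene, 4 °C
Reagents that add atoms: none
Why: Zinc–ProPhenol-catalysed (Trost) asymmetric alkynylation of an α,β-unsaturated aldehyde, in which the dinuclear zinc catalyst binds the aldehyde and the alkynylzinc formed from 6 and Me2Zn and delivers the alkynyl group to one carbonyl face, setting the C8 carbinol ((4R) in 10) under ligand control.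

Step 9
Reactants: 10 (2Z,4R,8S)-2-iodo-8,12-dimethyl-8-(triethylsilyloxy)trideca-2,11-dien-5-yn-4-ol
Product: 11 (2Z,4S,5Z,8S)-2-iodo-8,12-dimethyl-8-(triethylsilyloxy)trideca-2,5,11-trien-4-ol
Conditions: H2 (1 atm), Pd/CaCO3 poisoned with Pb(OAc)2, quinoline, EtOAc, 0 °C, stopped at one equivalent of H2
Reagents that add atoms: none
Why: Lindlar semihydrogenation delivers H2 syn on the poisoned palladium surface and converts the C6≡C7 alkyne into the Z alkene, quinoline and low temperature being used to spare the vinylic C–I bond and the trisubstituted alkenes (the carbinol descriptor changes to S only through the priority rules).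

Step 10
Reactants: 11 (2Z,4S,5Z,8S)-2-iodo-8,12-dimethyl-8-(triethylsilyloxy)trideca-2,5,11-trien-4-ol
Product: 12 (1R,2Z)-1-[(2S,3R)-3-{(2S)-4-(3,3-dimethyloxiran-2-yl)-2-methyl-2-(triethylsilyloxy)butyl}oxiran-2-yl]-3-iodobut-2-en-1-ol (both epimers at the dimethyloxirane carbon)
Conditions: mCPBA (2.3 equiv), NaHCO3, CH2Cl2, 0 °C
Reagents that add atoms: 3-chloroperoxybenzoic acid, OOC(=O)c1cccc(Cl)c1
Why: Henbest-type hydroxyl-directed peracid epoxidation, in which allylic 1,3-strain holds H8 of the Z-allylic alcohol in the plane of C6=C7 so that the hydrogen-bonded peracid delivers oxygen syn to the C8 hydroxyl and should give the threo (6R,7S) cis-epoxide; the iodoalkene is deactivated, and the electron-rich remote alkene is epoxidised on purpose as a masked C1 aldehyde.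

Step 11
Reactants: 12 (1R,2Z)-1-[(2S,3R)-3-{(2S)-4-(3,3-dimethyloxiran-2-yl)-2-methyl-2-(triethylsilyloxy)butyl}oxiran-2-yl]-3-iodobut-2-en-1-ol; 13 2-(diethoxyphosphoryl)acetic acid
Product: 14 2-(diethoxyphosphoryl)acetate ester of 12 at the C8 hydroxyl
Conditions: DCC, DMAP (cat.), CH2Cl2, 0 °C → rt
Reagents that add atoms: none
Why: Steglich esterification of the hindered secondary allylic alcohol under neutral conditions leaves both epoxides, the silyl ether and the C8 stereocentre untouched and installs C11 and C12 on the C8 oxygen.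

Step 12
Reactants: 14 2-(diethoxyphosphoryl)acetate ester of 12
Product: 16 (4S,5S)-4-[(1R,3S)-5-(3,3-dimethyloxiran-2-yl)-1-hydroxy-3-methyl-3-(triethylsilyloxy)pentyl]-5-[(Z)-2-iodoprop-1-en-1-yl]-3-methylideneoxolan-2-one, via phosphono lactone 15 (not isolated)
Conditions: NaH (1.05 equiv), THF, 0 → 45 °C; then (CH2O)n, 0 °C → rt
Reagents that add atoms: paraformaldehyde (as formaldehyde), C=O
Why: Deprotonation gives the phosphonate-stabilised carbanion at C11, which attacks the epoxide carbon C7 from the side opposite the C7–O bond and closes the five-membered lactone ring (O–C8–C7–C11–C12) in the 5-exo-tet mode; the C6 alkoxide set free is quenched at once by proton transfer from the more acidic C11–H, and the resulting α-phosphono lactone carbanion undergoes Horner–Wadsworth–Emmons olefination with formaldehyde to install C13. The closest known reaction types are the Stork-type cyclisation of epoxides with tethered stabilised carbanions (epoxy nitriles, epoxy malonates), the opening of epoxides by sodium phosphonoacetates in the Wadsworth–Emmons cyclopropanation, and the methylenation of α-phosphono-γ-lactones with formaldehyde. C7 is set by SN2 inversion, which is stereospecific and places C11 cis to the C8 oxygen tether, so that the cis β,γ-disubstituted lactone results; C6 keeps the configuration of its epoxide C–O bond (O6 anti to C11) and C8 is not touched. The step needs 5-exo attack at C7 and not 6-endo attack at C6: the three-atom O–C(=O)–C tether reaches the collinear backside trajectory at C7, and the smaller ring is the kinetically preferred one in epoxide cyclisations of this kind. It also needs the carbanion to leave the remote dimethyloxirane and the vinyl iodide alone, which is secured by distance and by the inertness of an sp2 C–I bond to soft carbanions, while the mild temperature keeps the adduct away from the phosphoryl-transfer/cyclopropanation path that needs much stronger heating.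

Step 13
Reactants: 16 (4S,5S)-4-[(1R,3S)-5-(3,3-dimethyloxiran-2-yl)-1-hydroxy-3-methyl-3-(triethylsilyloxy)pentyl]-5-[(Z)-2-iodoprop-1-en-1-yl]-3-methylideneoxolan-2-one; 17 tigloyl chloride
Product: 18 (1R,3S)-5-(3,3-dimethyloxiran-2-yl)-1-[(2S,3S)-2-[(Z)-2-iodoprop-1-en-1-yl]-4-methylidene-5-oxooxolan-3-yl]-3-methyl-3-(triethylsilyloxy)pentyl (E)-2-methylbut-2-enoate
Conditions: pyridine, DMAP (cat.), CH2Cl2, 0 °C → rt
Reagents that add atoms: none
Why: DMAP-catalysed acylation of the secondary C6 alcohol with pyridine as the only base avoids ketene formation from the acid chloride, so the E geometry of the tiglate is kept and the hydroxy lactone is capped before the lactone can migrate to O6.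

Step 14
Reactants: 18 (1R,3S)-5-(3,3-dimethyloxiran-2-yl)-1-[(2S,3S)-2-[(Z)-2-iodoprop-1-en-1-yl]-4-methylidene-5-oxooxolan-3-yl]-3-methyl-3-(triethylsilyloxy)pentyl (E)-2-methylbut-2-enoate
Product: 20 (1R,3S)-1-[(2S,3S)-2-[(Z)-2-iodoprop-1-en-1-yl]-4-methylidene-5-oxooxolan-3-yl]-3-methyl-6-oxo-3-(triethylsilyloxy)hexyl (E)-2-methylbut-2-enoate, via glycol 19 (not isolated)
Conditions: H5IO6, THF/Et2O, 0 °C
Reagents that add atoms: none
Why: Periodic acid hydrolyses the acid-labile trisubstituted epoxide to the glycol and cleaves it in the same flask (epoxide-to-aldehyde degradation), unmasking the C1 aldehyde with loss of acetone, while the tertiary silyl ether, the esters and the vinyl iodide should survive the short exposure at 0 °C.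

Step 15
Reactants: 20 (1R,3S)-1-[(2S,3S)-2-[(Z)-2-iodoprop-1-en-1-yl]-4-methylidene-5-oxooxolan-3-yl]-3-methyl-6-oxo-3-(triethylsilyloxy)hexyl (E)-2-methylbut-2-enoate
Product: 21 (4S,6R,7S,8R,9Z)-1-hydroxy-6-[(E)-2-methylbut-2-enoyloxy]-4-(triethylsilyloxy)germacra-9,11(13)-dien-8,12-olide (both C1 epimers)
Conditions: CrCl2 (10 equiv), NiCl2 (cat.), DMSO/THF, rt, high dilution (slow addition)
Reagents that add atoms: none
Why: Nozaki–Hiyama–Kishi reaction, in which zerovalent nickel inserts into the vinylic C–I bond, the alkenyl group passes to trivalent chromium and adds to the aldehyde to close the ten-membered carbocycle at C1–C10 with retention of the Z alkene, the cis-fused lactone holding both chain ends on one face; the new C1 carbinol is expected as an epimer mixture and is fixed in steps 16 and 17.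

Step 16
Reactants: 21 (4S,6R,7S,8R,9Z)-1-hydroxy-6-[(E)-2-methylbut-2-enoyloxy]-4-(triethylsilyloxy)germacra-9,11(13)-dien-8,12-olide
Product: 22 (4S,6R,7S,8R,9Z)-6-[(E)-2-methylbut-2-enoyloxy]-1-oxo-4-(triethylsilyloxy)germacra-9,11(13)-dien-8,12-olide
Conditions: Dess–Martin periodinane, NaHCO3, CH2Cl2, 0 °C → rt
Reagents that add atoms: none
Why: Dess–Martin oxidation of the allylic alcohol converges both C1 epimers on one enone without touching the silyl ether, the esters or the exocyclic alkene.

Step 17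
Reactants: 22 (4S,6R,7S,8R,9Z)-6-[(E)-2-methylbut-2-enoyloxy]-1-oxo-4-(triethylsilyloxy)germacra-9,11(13)-dien-8,12-olide
Product: 23 (1S,4S,6R,7S,8R,9Z)-1-hydroxy-6-[(E)-2-methylbut-2-enoyloxy]-4-(triethylsilyloxy)germacra-9,11(13)-dien-8,12-olide
Conditions: (R)-2-methyl-CBS-oxazaborolidine, catecholborane, toluene, −78 °C
Reagents that add atoms: none
Why: Corey–Bakshi–Shibata reduction, in which the ketone binds the (R)-oxazaborolidine with the trisubstituted alkenyl group (C10) as the large and the C2 methylene as the small substituent so that hydride is delivered to the face giving the (1S) allylic alcohol, and at −78 °C 1,2-reduction outruns conjugate reduction while both enoates are inert.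

Step 18
Reactants: 23 (1S,4S,6R,7S,8R,9Z)-1-hydroxy-6-[(E)-2-methylbut-2-enoyloxy]-4-(triethylsilyloxy)germacra-9,11(13)-dien-8,12-olide
Product: 24 (1S,4S,6R,7S,8R,9Z)-1,4-dihydroxy-6-[(E)-2-methylbut-2-enoyloxy]germacra-9,11(13)-dien-8,12-olide (CNP0137971.1)
Conditions: HF·pyridine, pyridine, THF, 0 °C → rt
Reagents that add atoms: none
Why: Fluoride-induced cleavage of the tertiary triethylsilyl ether under buffered, non-basic conditions leaves the tiglate, the α-methylene lactone and the allylic alcohol untouched and affects no stereocentre.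

**Compound list**

1 | geraniol, (E)-3,7-dimethylocta-2,6-dien-1-ol | CC(C)=CCC/C(C)=C/CO | starting material
2 | (2S,3S)-2,3-epoxygeraniol, [(2S,3S)-3-methyl-3-(4-methylpent-3-en-1-yl)oxiran-2-yl]methanol | CC(C)=CCC[C@]1(C)O[C@H]1CO | intermediate
3 | (S)-3,7-dimethyloct-6-ene-1,3-diol | CC(C)=CCC[C@](C)(O)CCO | intermediate
4 | (S)-3,7-dimethyl-1,3-bis(triethylsilyloxy)oct-6-ene | CC(C)=CCC[C@](C)(O[Si](CC)(CC)CC)CCO[Si](CC)(CC)CC | intermediate
5 | (S)-3,7-dimethyl-3-(triethylsilyloxy)oct-6-enal | CC(C)=CCC[C@](C)(O[Si](CC)(CC)CC)CC=O | intermediate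
6 | (S)-4,8-dimethyl-4-(triethylsilyloxy)non-7-en-1-yne | CC(C)=CCC[C@](C)(O[Si](CC)(CC)CC)CC#C | intermediate
7 | but-2-yn-1-ol | CC#CCO | starting material
8 | (Z)-3-iodobut-2-en-1-ol | C/C(I)=C/CO | intermediate
9 | (Z)-3-iodobut-2-enal | C/C(I)=C/C=O | intermediate
10 | (2Z,4R,8S)-2-iodo-8,12-dimethyl-8-(triethylsilyloxy)trideca-2,11-dien-5-yn-4-ol | CC(C)=CCC[C@](C)(O[Si](CC)(CC)CC)CC#C[C@H](O)/C=C(/C)I | intermediate
11 | (2Z,4S,5Z,8S)-2-iodo-8,12-dimethyl-8-(triethylsilyloxy)trideca-2,5,11-trien-4-ol | CC(C)=CCC[C@](C)(O[Si](CC)(CC)CC)C/C=C\[C@H](O)/C=C(/C)I | intermediate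
12 | (1R,2Z)-1-[(2S,3R)-3-{(2S)-4-(3,3-dimethyloxiran-2-yl)-2-methyl-2-(triethylsilyloxy)butyl}oxiran-2-yl]-3-iodobut-2-en-1-ol, both epimers at the dimethyloxirane carbon | CC1(C)OC1CC[C@](C)(O[Si](CC)(CC)CC)C[C@H]1O[C@H]1[C@H](O)/C=C(/C)I | intermediate
13 | 2-(diethoxyphosphoryl)acetic acid | CCOP(=O)(CC(=O)O)OCC | starting material
14 | (1R,2Z)-1-[(2R,3R)-3-{(2S)-4-(3,3-dimethyloxiran-2-yl)-2-methyl-2-(triethylsilyloxy)butyl}oxiran-2-yl]-3-iodobut-2-en-1-yl 2-(diethoxyphosphoryl)acetate | CC1(C)OC1CC[C@](C)(O[Si](CC)(CC)CC)C[C@H]1O[C@H]1[C@H](OC(=O)CP(=O)(OCC)OCC)/C=C(/C)I | intermediate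
15 | diethyl {(4S,5S)-4-[(1R,3S)-5-(3,3-dimethyloxiran-2-yl)-1-hydroxy-3-methyl-3-(triethylsilyloxy)pentyl]-5-[(Z)-2-iodoprop-1-en-1-yl]-2-oxooxolan-3-yl}phosphonate (formed as its sodium carbanion, not isolated) | CCOP(=O)(OCC)C1C(=O)O[C@H](/C=C(/C)I)[C@@H]1[C@H](O)C[C@@](C)(O[Si](CC)(CC)CC)CCC1OC1(C)C | intermediate
16 | (4S,5S)-4-[(1R,3S)-5-(3,3-dimethyloxiran-2-yl)-1-hydroxy-3-methyl-3-(triethylsilyloxy)pentyl]-5-[(Z)-2-iodoprop-1-en-1-yl]-3-methylideneoxolan-2-one | C=C1C(=O)O[C@H](/C=C(/C)I)[C@@H]1[C@H](O)C[C@@](C)(O[Si](CC)(CC)CC)CCC2OC2(C)C | intermediate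
17 | tigloyl chloride, (E)-2-methylbut-2-enoyl chloride | C/C=C(\C)C(=O)Cl | starting material
18 | (1R,3S)-5-(3,3-dimethyloxiran-2-yl)-1-[(2S,3S)-2-[(Z)-2-iodoprop-1-en-1-yl]-4-methylidene-5-oxooxolan-3-yl]-3-methyl-3-(triethylsilyloxy)pentyl (E)-2-methylbut-2-enoate | C=C1C(=O)O[C@H](/C=C(/C)I)[C@@H]1[C@H](OC(=O)/C(C)=C/C)C[C@@](C)(O[Si](CC)(CC)CC)CCC2OC2(C)C | intermediate
19 | (1R,3S)-6,7-dihydroxy-1-[(2S,3S)-2-[(Z)-2-iodoprop-1-en-1-yl]-4-methylidene-5-oxooxolan-3-yl]-3,7-dimethyl-3-(triethylsilyloxy)octyl (E)-2-methylbut-2-enoate (glycol, not isolated) | C=C1C(=O)O[C@H](/C=C(/C)I)[C@@H]1[C@H](OC(=O)/C(C)=C/C)C[C@@](C)(O[Si](CC)(CC)CC)CCC(O)C(C)(C)O | intermediate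
20 | (1R,3S)-1-[(2S,3S)-2-[(Z)-2-iodoprop-1-en-1-yl]-4-methylidene-5-oxooxolan-3-yl]-3-methyl-6-oxo-3-(triethylsilyloxy)hexyl (E)-2-methylbut-2-enoate | C=C1C(=O)O[C@H](/C=C(/C)I)[C@@H]1[C@H](OC(=O)/C(C)=C/C)C[C@@](C)(O[Si](CC)(CC)CC)CCC=O | intermediate
21 | (4S,6R,7S,8R,9Z)-1-hydroxy-6-[(E)-2-methylbut-2-enoyloxy]-4-(triethylsilyloxy)germacra-9,11(13)-dien-8,12-olide, both C1 epimers | C=C1C(=O)O[C@@H]2/C=C(/C)C(O)CC[C@](C)(O[Si](CC)(CC)CC)C[C@@H](OC(=O)/C(C)=C/C)[C@H]12 | intermediate
22 | (4S,6R,7S,8R,9Z)-6-[(E)-2-methylbut-2-enoyloxy]-1-oxo-4-(triethylsilyloxy)germacra-9,11(13)-dien-8,12-olide | C=C1C(=O)O[C@@H]2/C=C(/C)C(=O)CC[C@](C)(O[Si](CC)(CC)CC)C[C@@H](OC(=O)/C(C)=C/C)[C@H]12 | intermediate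
23 | (1S,4S,6R,7S,8R,9Z)-1-hydroxy-6-[(E)-2-methylbut-2-enoyloxy]-4-(triethylsilyloxy)germacra-9,11(13)-dien-8,12-olide | C=C1C(=O)O[C@@H]2/C=C(/C)[C@@H](O)CC[C@](C)(O[Si](CC)(CC)CC)C[C@@H](OC(=O)/C(C)=C/C)[C@H]12 | intermediate
24 | (1S,4S,6R,7S,8R,9Z)-1,4-dihydroxy-6-[(E)-2-methylbut-2-enoyloxy]germacra-9,11(13)-dien-8,12-olide, CNP0137971.1 | C=C1C(=O)O[C@@H]2/C=C(/C)[C@@H](O)CC[C@](C)(O)C[C@@H](OC(=O)/C(C)=C/C)[C@H]12 | target

**Step count and risks**

Total step count: 18. Longest linear sequence: 16 steps (from 1 through steps 1–5 and 8–18).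

The three steps most likely to fail:

Step 12 (key step). The ring closure may be slow because the ester has to reach its s-cis rotamer and the phosphonate carbanion is only moderately nucleophilic. The epoxide may also be opened 6-endo at C6, or the lactone may migrate from O8 to the free O6 before work-up. Fallback, from 12 back to 16: 12 is heated with Meldrum's acid (pyridine, toluene, 80 °C) to give the hydrogen malonate F1. LiN(SiMe3)2 (2.2 equiv, THF, −78 → 40 °C) generates the more nucleophilic enolate–carboxylate dianion, which opens the epoxide at C7 in the same 5-exo sense to give the α-carboxy lactone F2. Aqueous formaldehyde and Et2NH (dioxane, rt → 50 °C) then effect decarboxylative Mannich methylenation to 16, where the route is rejoined at step 13.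

Step 15. Closure of the strained ten-membered ring may lose out to intermolecular coupling or to reductive loss of the vinylic iodine. Fallback, from 20 back to 22: Pinnick oxidation (NaClO2, NaH2PO4, 2-methylbut-2-ene, t-BuOH/H2O) gives the carboxylic acid F3. 2,2′-Dipyridyl disulfide and PPh3 convert it into the S-(2-pyridyl) thioester F4. A nickel/zirconium-mediated reductive acyl–alkenyl coupling (NiBr2(dtbbpy) cat., Cp2ZrCl2, Zn, DMI, high dilution) closes the ring directly as enone 22, where the route is rejoined at step 17.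

Step 9. The semihydrogenation may be accompanied by hydrogenolysis of the vinylic C–I bond or by over-reduction. Fallback, from 5 back to 11, in which the iodide is made only after the Z alkene exists: Z-selective Horner–Wadsworth–Emmons olefination of 5 with ethyl (diphenoxyphosphoryl)acetate (NaH, THF, −78 °C) gives the Z-enoate F5. Reduction with (i-Bu)2AlH (CH2Cl2, −78 °C) gives the Z-allylic alcohol F6. Dess–Martin periodinane/NaHCO3 at 0 °C gives the Z-enal F7. Zinc–ProPhenol alkynylation with propyne (Me2Zn, (R,R)-ProPhenol, Ph3P=O, toluene) gives the enynol F8. Hydroalumination/iodination as in step 6 (NaAlH2(OCH2CH2OCH3)2; then I2) then gives 11.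

**Further compounds**

F1 | step 12 | 3-{(1R,2Z)-1-[(2R,3R)-3-{(2S)-4-(3,3-dimethyloxiran-2-yl)-2-methyl-2-(triethylsilyloxy)butyl}oxiran-2-yl]-3-iodobut-2-en-1-yloxy}-3-oxopropanoic acid (hydrogen malonate of 12) | CC1(C)OC1CC[C@](C)(O[Si](CC)(CC)CC)C[C@H]1O[C@H]1[C@H](OC(=O)CC(=O)O)/C=C(/C)I
F2 | step 12 | (4S,5S)-4-[(1R,3S)-5-(3,3-dimethyloxiran-2-yl)-1-hydroxy-3-methyl-3-(triethylsilyloxy)pentyl]-5-[(Z)-2-iodoprop-1-en-1-yl]-2-oxooxolane-3-carboxylic acid | OC(=O)C1C(=O)O[C@H](/C=C(/C)I)[C@@H]1[C@H](O)C[C@@](C)(O[Si](CC)(CC)CC)CCC1OC1(C)C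
F3 | step 15 | (4S,6R)-6-[(2S,3S)-2-[(Z)-2-iodoprop-1-en-1-yl]-4-methylidene-5-oxooxolan-3-yl]-4-methyl-6-[(E)-2-methylbut-2-enoyloxy]-4-(triethylsilyloxy)hexanoic acid | C=C1C(=O)O[C@H](/C=C(/C)I)[C@@H]1[C@H](OC(=O)/C(C)=C/C)C[C@@](C)(O[Si](CC)(CC)CC)CCC(=O)O
F4 | step 15 | S-(pyridin-2-yl) thioester of F3 | C=C1C(=O)O[C@H](/C=C(/C)I)[C@@H]1[C@H](OC(=O)/C(C)=C/C)C[C@@](C)(O[Si](CC)(CC)CC)CCC(=O)Sc1ccccn1
F5 | step 9 | ethyl (2Z,5S)-5,9-dimethyl-5-(triethylsilyloxy)deca-2,8-dienoate | CC(C)=CCC[C@](C)(O[Si](CC)(CC)CC)C/C=C\C(=O)OCC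
F6 | step 9 | (2Z,5S)-5,9-dimethyl-5-(triethylsilyloxy)deca-2,8-dien-1-ol | CC(C)=CCC[C@](C)(O[Si](CC)(CC)CC)C/C=C\CO
F7 | step 9 | (2Z,5S)-5,9-dimethyl-5-(triethylsilyloxy)deca-2,8-dienal | CC(C)=CCC[C@](C)(O[Si](CC)(CC)CC)C/C=C\C=O
F8 | step 9 | (4S,5Z,8S)-8,12-dimethyl-8-(triethylsilyloxy)trideca-5,11-dien-2-yn-4-ol | CC(C)=CCC[C@](C)(O[Si](CC)(CC)CC)C/C=C\[C@H](O)C#CC
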